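**Strategy.** The oxolane is disconnected at C2–aryl (aryllithium addition to a γ-lactone, then oxocarbenium reduction) and, decisively, at O1–C5. The lactone ring O1–C2(=O)–C3–C4–C5 is not cyclised but grown from a four-membered carbocycle. Baeyer–Villiger oxidation of an all-trans 2-aryl-3,4-bis(benzyloxymethyl)cyclobutanone inserts O1 between the carbonyl carbon (future C2) and the trimethoxyphenyl-bearing carbon (future C5) with retention, so the C3/C4/C5 array is carried over intact. The cyclobutanone comes from an auxiliary-controlled [2+2] of an aryl ketene acetal with di-(−)-menthyl fumarate, which fixes C4. C3 and C5 follow by α-equilibration.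

Key step: step 7

Assumption: di-(−)-menthyl fumarate is taken to induce the same facial sense with the aryl ketene acetal as with the parent 1,1-dimethoxyethene, i.e. S configuration at the ring carbon remote from the acetal carbon.

**Step 1**
Reactants: 1 (3,4,5-trimethoxyphenyl)acetonitrile
Product: 3 5-(2,2,2-trimethoxyethyl)-1,2,3-trimethoxybenzene (trimethyl orthoester), via imidate hydrochloride 2 (not isolated)
Conditions: HCl (g), MeOH (1.1 equiv), Et2O, 0 °C; then MeOH, rt
Reagents that add atoms: methanol, CO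
Why: Pinner reaction of the nitrile to the methyl imidate hydrochloride, whose alcoholysis should give the orthoester and ammonium chloride.

**Step 2**
Reactants: 3 trimethyl orthoester
Product: 4 5-(2,2-dimethoxyethenyl)-1,2,3-trimethoxybenzene (aryl ketene dimethyl acetal)
Conditions: TMSOTf, i-Pr2NEt, CH2Cl2, −20 °C → rt; used crude
Reagents that add atoms: none
Why: Silyl triflate ionises the orthoester to a dialkoxycarbenium ion, and the amine removes the acidic benzylic proton (Gassman-type elimination of methanol) to give the conjugated ketene acetal.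

**Step 3**
Reactants: 4 aryl ketene dimethyl acetal; 5 di-(1R,2S,5R)-menthyl fumarate
Product: 6 di-(1R,2S,5R)-menthyl (1S,2R,4R)-3,3-dimethoxy-4-(3,4,5-trimethoxyphenyl)cyclobutane-1,2-dicarboxylate
Conditions: Et2AlCl, toluene/hexane, −78 °C
Reagents that add atoms: none
Why: Lewis-acid-promoted stepwise [2+2] of a ketene acetal with a fumarate, in which the menthyl groups of the Al-bound fumarate shield one face, so the nucleophilic aryl-bearing carbon should add to set C1 (future C4 of the target) as S.

**Step 4**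
Reactants: 6 cyclobutane diester
Product: 7 [(1S,2S,3R)-4,4-dimethoxy-3-(3,4,5-trimethoxyphenyl)cyclobutane-1,2-diyl]dimethanol
Conditions: LiAlH4, THF, 0 °C → rt; Fieser work-up
Reagents that add atoms: none
Why: Hydride reduction of both esters to primary alcohols releases the auxiliary as menthol and leaves the ketal untouched.

**Step 5**
Reactants: 7 diol
Product: 8 5-[(1R,2S,3S)-2,3-bis(benzyloxymethyl)-4,4-dimethoxycyclobutyl]-1,2,3-trimethoxybenzene
Conditions: NaH, BnBr, TBAI (cat.), THF/DMF, 0 °C → rt
Reagents that add atoms: benzyl bromide, BrCc1ccccc1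
Why: Williamson etherification protects both primary alcohols as benzyl ethers, which survive all later steps and fall together at the end.

**Step 6**
Reactants: 8 dibenzyl ether ketal
Product: 9 (2R,3S,4S)-3,4-bis(benzyloxymethyl)-2-(3,4,5-trimethoxyphenyl)cyclobutan-1-one
Conditions: 1 M H2SO4, MeCN, rt
Reagents that add atoms: water, O
Why: Acid hydrolysis of the dimethyl ketal frees the ketone, and acid-mediated enolisation should equilibrate both α-carbons (C2 and C4) to the all-trans isomer dictated by the fixed C3.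

**Step 7**
Reactants: 9 cyclobutanone
Product: 11 (3S,4S,5R)-3,4-bis(benzyloxymethyl)-5-(3,4,5-trimethoxyphenyl)oxolan-2-one, via Criegee adduct 10 (not isolated)
Conditions: mCPBA, CH2Cl2, 0 °C → rt
Reagents that add atoms: meta-chloroperoxybenzoic acid, OOC(=O)c1cccc(Cl)c1
Why: The peracid adds to the strained carbonyl to give the Criegee adduct, which collapses by a 1,2-shift of a ring carbon from carbon to oxygen with loss of 3-chlorobenzoate (Baeyer–Villiger oxidation of a cyclobutanone to a γ-butyrolactone). No ring is closed by cyclisation: the four-membered carbocycle is enlarged to the five-membered oxolanone by insertion of O between C1 and C2, driven by release of ring strain. No new stereocentre is formed; the migrating benzylic carbon keeps its configuration, so the trans,trans array becomes C3/C4/C5 of the lactone unchanged. The step needs regioselective migration of the aryl-bearing α-carbon over the other secondary α-carbon. This is secured by the cation-stabilising electron-rich benzylic position and by the inductively deactivating benzyloxymethyl group on the competing carbon. Chemoselectivity over arene oxidation rests on the much higher rate of Baeyer–Villiger oxidation of cyclobutanones at 0 °C.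

**Step 8**
Reactants: 12 4-bromo-2,6-dimethoxyphenol
Product: 13 2-(benzyloxy)-5-bromo-1,3-dimethoxybenzene
Conditions: BnBr, K2CO3, DMF, rt
Reagents that add atoms: benzyl bromide, BrCc1ccccc1
Why: O-Alkylation of the phenoxide (Williamson) masks the phenol for the organolithium step.

**Step 9**
Reactants: 11 lactone; 13 aryl bromide
Product: 15 (3S,4S,5R)-2-[4-(benzyloxy)-3,5-dimethoxyphenyl]-3,4-bis(benzyloxymethyl)-5-(3,4,5-trimethoxyphenyl)oxolan-2-ol (anomeric mixture), via aryllithium 14 (not isolated)
Conditions: 13, n-BuLi, THF, −78 °C; then 11, −78 °C; aq. NH4Cl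
Reagents that add atoms: none
Why: Bromine–lithium exchange gives the aryllithium, which should add once to the lactone carbonyl at −78 °C because the tetrahedral alkoxide persists until quench; carbonyl addition is expected to outrun α-deprotonation.

**Step 10**
Reactants: 15 hemiketal
Product: 16 (2R,3S,4S,5R)-2-[4-(benzyloxy)-3,5-dimethoxyphenyl]-3,4-bis(benzyloxymethyl)-5-(3,4,5-trimethoxyphenyl)oxolane
Conditions: Et3SiH, BF3·OEt2, CH2Cl2, −78 → −40 °C
Reagents that add atoms: none
Why: Reductive deoxygenation through the 2-aryl oxocarbenium ion, in which hydride should attack the envelope from the inside face (syn to the C3 substituent, anti to the C4 substituent), placing the new aryl group trans to C3 and giving the all-trans, thermodynamically preferred oxolane.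

**Step 11**
Reactants: 16 tribenzyl ether
Product: 17 4-[(2R,3S,4S,5R)-3,4-bis(hydroxymethyl)-5-(3,4,5-trimethoxyphenyl)oxolan-2-yl]-2,6-dimethoxyphenol (target)
Conditions: H2 (1 atm), 10% Pd/C, EtOAc/MeOH, rt
Reagents that add atoms: none
Why: Hydrogenolysis should cleave the two alkyl benzyl ethers and the aryl benzyl ether faster than the hindered ring benzylic C–O bonds, leaving the four stereocentres untouched.

**Compound list**

1 | (3,4,5-trimethoxyphenyl)acetonitrile | COc1cc(CC#N)cc(OC)c1OC | starting material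
2 | methyl 2-(3,4,5-trimethoxyphenyl)acetimidate hydrochloride | COC(=[NH2+])Cc1cc(OC)c(OC)c(OC)c1.[Cl-] | intermediate
3 | 5-(2,2,2-trimethoxyethyl)-1,2,3-trimethoxybenzene | COc1cc(CC(OC)(OC)OC)cc(OC)c1OC | intermediate
4 | 5-(2,2-dimethoxyethenyl)-1,2,3-trimethoxybenzene | COC(OC)=Cc1cc(OC)c(OC)c(OC)c1 | intermediate
5 | di-(1R,2S,5R)-menthyl fumarate | O=C(/C=C/C(=O)O[C@@H]1C[C@H](C)CC[C@H]1C(C)C)O[C@@H]1C[C@H](C)CC[C@H]1C(C)C | starting material
6 | di-(1R,2S,5R)-menthyl (1S,2R,4R)-3,3-dimethoxy-4-(3,4,5-trimethoxyphenyl)cyclobutane-1,2-dicarboxylate | COC1(OC)[C@@H](c2cc(OC)c(OC)c(OC)c2)[C@H](C(=O)O[C@@H]2C[C@H](C)CC[C@H]2C(C)C)[C@H]1C(=O)O[C@@H]1C[C@H](C)CC[C@H]1C(C)C | intermediate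
7 | [(1S,2S,3R)-4,4-dimethoxy-3-(3,4,5-trimethoxyphenyl)cyclobutane-1,2-diyl]dimethanol | COC1(OC)[C@@H](c2cc(OC)c(OC)c(OC)c2)[C@H](CO)[C@H]1CO | intermediate
8 | 5-[(1R,2S,3S)-2,3-bis(benzyloxymethyl)-4,4-dimethoxycyclobutyl]-1,2,3-trimethoxybenzene | COC1(OC)[C@@H](c2cc(OC)c(OC)c(OC)c2)[C@H](COCc2ccccc2)[C@H]1COCc1ccccc1 | intermediate
9 | (2R,3S,4S)-3,4-bis(benzyloxymethyl)-2-(3,4,5-trimethoxyphenyl)cyclobutan-1-one | O=C1[C@@H](c2cc(OC)c(OC)c(OC)c2)[C@H](COCc2ccccc2)[C@H]1COCc1ccccc1 | intermediate
10 | Criegee adduct of 9 with mCPBA (1-hydroxycyclobutyl 3-chloroperbenzoate) | OC1(OOC(=O)c2cccc(Cl)c2)[C@@H](c2cc(OC)c(OC)c(OC)c2)[C@H](COCc2ccccc2)[C@H]1COCc1ccccc1 | intermediate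
11 | (3S,4S,5R)-3,4-bis(benzyloxymethyl)-5-(3,4,5-trimethoxyphenyl)oxolan-2-one | O=C1O[C@@H](c2cc(OC)c(OC)c(OC)c2)[C@H](COCc2ccccc2)[C@H]1COCc1ccccc1 | intermediate
12 | 4-bromo-2,6-dimethoxyphenol | COc1cc(Br)cc(OC)c1O | starting material
13 | 2-(benzyloxy)-5-bromo-1,3-dimethoxybenzene | COc1cc(Br)cc(OC)c1OCc1ccccc1 | intermediate
14 | [4-(benzyloxy)-3,5-dimethoxyphenyl]lithium | [Li]c1cc(OC)c(OCc2ccccc2)c(OC)c1 | intermediate
15 | (3S,4S,5R)-2-[4-(benzyloxy)-3,5-dimethoxyphenyl]-3,4-bis(benzyloxymethyl)-5-(3,4,5-trimethoxyphenyl)oxolan-2-ol | OC1(c2cc(OC)c(OCc3ccccc3)c(OC)c2)O[C@@H](c2cc(OC)c(OC)c(OC)c2)[C@H](COCc2ccccc2)[C@H]1COCc1ccccc1 | intermediate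
16 | (2R,3S,4S,5R)-2-[4-(benzyloxy)-3,5-dimethoxyphenyl]-3,4-bis(benzyloxymethyl)-5-(3,4,5-trimethoxyphenyl)oxolane | COc1cc([C@@H]2O[C@@H](c3cc(OC)c(OC)c(OC)c3)[C@H](COCc3ccccc3)[C@H]2COCc2ccccc2)cc(OC)c1OCc1ccccc1 | intermediate
17 | 4-[(2R,3S,4S,5R)-3,4-bis(hydroxymethyl)-5-(3,4,5-trimethoxyphenyl)oxolan-2-yl]-2,6-dimethoxyphenol | COc1cc([C@@H]2O[C@@H](c3cc(OC)c(OC)c(OC)c3)[C@H](CO)[C@H]2CO)cc(OC)c1O | target

**Step count.** Total: 11 steps. Longest linear sequence: 10 steps (steps 1–7, 9, 10, 11).

**Steps most likely to fail, with fallbacks**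

Step 3. The β-aryl ketene acetal is more hindered than the parent, so the cycloaddition may stall at the open-chain conjugate adduct, or facial discrimination by the menthyl groups may erode. The fallback sets out from nitrile 1 and returns at cyclobutanone 9. Alkaline hydrolysis (KOH, aq. EtOH, reflux; then acid) would give (3,4,5-trimethoxyphenyl)acetic acid F1. Coupling with (2R,5R)-2,5-dimethylpyrrolidine (EDC, HOBt) would give the C2-symmetric amide F2. Activation with Tf2O and 2,6-di-tert-butyl-4-methylpyridine in 1,2-dichloroethane in the presence of (Z)-1,4-bis(benzyloxy)but-2-ene would generate a chiral keteniminium ion, whose [2+2] with the alkene would give the cyclobutaniminium triflate F3. Aqueous hydrolysis and acid equilibration of the two α-carbons would converge on 9. Only the β-carbon has to be set by the auxiliary; if the induction proved opposite, the antipodal amine would be used.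

Step 7. Migration of the wrong α-carbon or peracid attack on the trimethoxyphenyl ring would erode the lactone. The fallback sets out from 9 and returns at 11. Irradiation of 9 in methanol (Pyrex, about 300 nm) should cause Norrish type I cleavage of the weaker benzylic C1–C2 bond. The resulting acyl/benzyl biradical should reclose on oxygen to an oxacarbene, which methanol traps to give, with retention at the benzylic carbon, the ring-expanded methyl acetal (3S,4S,5R)-3,4-bis(benzyloxymethyl)-2-methoxy-5-(3,4,5-trimethoxyphenyl)oxolane F4. Jones oxidation (CrO3, H2SO4, acetone, 0 °C) of this cyclic acetal would give lactone 11.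

Step 10. Hydride delivery to the oxocarbenium ion may show poor facial selectivity, or Lewis-acid ionisation of the electron-rich benzylic C–O bonds may scramble C2 or C5. The fallback sets out from 11 and returns at 16, introducing the aryl group as the nucleophile instead of hydride. DIBAL-H (CH2Cl2, −78 °C) would give the lactol (3S,4S,5R)-3,4-bis(benzyloxymethyl)-5-(3,4,5-trimethoxyphenyl)oxolan-2-ol F5. Benzenesulfinic acid and CaCl2 in CH2Cl2 would convert it into the 2-(phenylsulfonyl)oxolane F6. Treatment with [4-(benzyloxy)-3,5-dimethoxyphenyl]magnesium bromide F7 (from 13 and Mg in THF) and ZnBr2 would displace the sulfinate through the oxocarbenium ion. The aryl group should enter anti to the C3 substituent and give 16.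

**Further compounds**

F1 | step 3 | (3,4,5-trimethoxyphenyl)acetic acid | COc1cc(CC(=O)O)cc(OC)c1OC
F2 | step 3 | 1-[(2R,5R)-2,5-dimethylpyrrolidin-1-yl]-2-(3,4,5-trimethoxyphenyl)ethan-1-one | COc1cc(CC(=O)N2[C@H](C)CC[C@H]2C)cc(OC)c1OC
F3 | step 3 | (2R,5R)-1-[(2R,3S,4S)-3,4-bis(benzyloxymethyl)-2-(3,4,5-trimethoxyphenyl)cyclobutylidene]-2,5-dimethylpyrrolidinium triflate | C[C@@H]1CC[C@@H](C)[N+]1=C1[C@@H](c2cc(OC)c(OC)c(OC)c2)[C@H](COCc2ccccc2)[C@@H]1COCc1ccccc1.[O-]S(=O)(=O)C(F)(F)F
F4 | step 7 | (3S,4S,5R)-3,4-bis(benzyloxymethyl)-2-methoxy-5-(3,4,5-trimethoxyphenyl)oxolane | COC1O[C@@H](c2cc(OC)c(OC)c(OC)c2)[C@H](COCc2ccccc2)[C@H]1COCc1ccccc1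
F5 | step 10 | (3S,4S,5R)-3,4-bis(benzyloxymethyl)-5-(3,4,5-trimethoxyphenyl)oxolan-2-ol | OC1O[C@@H](c2cc(OC)c(OC)c(OC)c2)[C@H](COCc2ccccc2)[C@H]1COCc1ccccc1
F6 | step 10 | (3S,4S,5R)-3,4-bis(benzyloxymethyl)-2-(phenylsulfonyl)-5-(3,4,5-trimethoxyphenyl)oxolane | O=S(=O)(c1ccccc1)C1O[C@@H](c2cc(OC)c(OC)c(OC)c2)[C@H](COCc2ccccc2)[C@H]1COCc1ccccc1
F7 | step 10 | [4-(benzyloxy)-3,5-dimethoxyphenyl]magnesium bromide | Br[Mg]c1cc(OC)c(OCc2ccccc2)c(OC)c1
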